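## Plan

1. **Cuts** (imidazo[1,2-a]pyrazin-3(7H)-one numbering). The two phenols are masked as benzyl ethers. The pyrazine ring is opened at N4–C5 and C5–C6, which releases C5 as the carbon of a formamide acetal. Then C6=N7 is cut to 4-benzyloxybenzaldehyde, N4–C8a to a dipeptide amide, and C8a–N1 to phenylalanine and tyrosine.
2. **Enabling feature.** C5 (formate level) and C6 (aldehyde level) are both electrophilic carbons by origin. In the open precursor, C8–H sits between the amidine carbon C8a of the imidazolone ring and the imine nitrogen N7. An alkoxide can therefore turn C8–N7–C6 into a 2-azaallyl anion, and C6 becomes a nucleophile.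
3. **Forward order.** The Phe–Tyr chain is joined, the five-membered imidazolone ring is closed first, and the aldimine is placed on the C8 nitrogen. The six-membered ring is closed last around the one-carbon unit, and debenzylation ends the route.
4. **Stereochemistry.** The target has none. The L-amino acids only deliver the C8 and C2 side chains, and their centres become trigonal in the key step.

Key step: step 6

Remark: the target SMILES holds no stereocentre and no stereogenic double bond, so one achiral compound is aimed at. The imidazolone intermediates are drawn in their nominal (S,S) form, and epimerisation at these labile centres has no consequence.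

Remark: from the imidazolone stage onward, all operations use degassed solvents under argon, because the C–H next to the ring carbonyl autoxidises.

## Route

Step 1
Reactants: 1 N-Boc-L-phenylalanine; 2 O-benzyl-L-tyrosine methyl ester hydrochloride
Product: 4 Boc-L-Phe-L-Tyr(Bn)-OMe, via Boc-L-Phe-OBt active ester 3 (not isolated)
Conditions: EDC·HCl, HOBt, i-Pr2NEt, CH2Cl2, 0 °C → rt
Reagents that add atoms: none
Why: Carbodiimide/HOBt peptide coupling: EDC turns acid 1 into the benzotriazolyl ester 3, which acylates the liberated amine of 2, and the urethane on nitrogen suppresses oxazolone formation so that both L-centres are carried over unchanged.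

Step 2
Reactants: 4 Boc-L-Phe-L-Tyr(Bn)-OMe
Product: 5 Boc-L-Phe-L-Tyr(Bn)-NH2
Conditions: NH3 (7 M in MeOH), rt, sealed flask
Reagents that add atoms: ammonia, N
Why: Ammonolysis of an unhindered peptide methyl ester in methanolic ammonia is a routine ester-to-carboxamide exchange that should leave the Boc group, the peptide bond and the aryl benzyl ether untouched.

Step 3
Reactants: 5 Boc-L-Phe-L-Tyr(Bn)-NH2
Product: 6 (5S)-5-(4-benzyloxybenzyl)-2-[(1S)-1-(Boc-amino)-2-phenylethyl]-3,5-dihydro-4H-imidazol-4-one
Conditions: NaOH (2 equiv), degassed EtOH–H2O, 70 °C, Ar; then AcOH to pH 6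
Reagents that add atoms: none
Why: Base-mediated cyclodehydration of an α-acylamino carboxamide, the classical entry to 3,5-dihydro-4H-imidazol-4-ones: the deprotonated primary amide adds to the neighbouring Phe carbonyl (5-exo-trig), hydroxide leaves, and the acidic product is drawn out of the equilibrium as its delocalised sodium salt, while Boc and benzyl ether tolerate hydroxide and oxygen is kept out because the C5–H anion autoxidises.

Step 4
Reactants: 6 Boc-protected aminoalkyl imidazolone
Product: 7 (5S)-2-[(1S)-1-amino-2-phenylethyl]-5-(4-benzyloxybenzyl)-3,5-dihydro-4H-imidazol-4-one dihydrochloride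
Conditions: HCl (4 M in dioxane), 0 °C → rt; evaporation
Reagents that add atoms: hydrogen chloride, Cl
Why: Acidolytic Boc cleavage under anhydrous conditions, in which the aryl benzyl ether is inert, the ring cannot be hydrolysed for want of water, and the product is kept as a salt in which neither the amine nor the oxidisable C5–H position is reactive.

Step 5
Reactants: 7 aminoalkyl imidazolone dihydrochloride; 8 4-benzyloxybenzaldehyde
Product: 9 (E)-4-benzyloxybenzaldimine of (5S)-2-[(1S)-1-amino-2-phenylethyl]-5-(4-benzyloxybenzyl)-3,5-dihydro-4H-imidazol-4-one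
Conditions: Et3N (2 equiv), 4 Å MS, CH2Cl2, rt, Ar
Reagents that add atoms: none
Why: Schiff base condensation of a primary amine with a non-enolisable aromatic aldehyde over a desiccant, in which conjugation with the electron-rich arene should favour the open (E)-aldimine and the acid-free medium should hold back ring closure of the lactam N–H onto the imine carbon; the crude product is used without chromatography.

Step 6
Reactants: 9 (E)-aldimine of the aminoalkyl imidazolone; 10 N,N-dimethylformamide dineopentyl acetal
Product: 14 O,O'-dibenzylcoelenterazine, via N4-aminal ester 11 (not isolated), via 5-dimethylamino-5,6-dihydro bicycle 12 (not isolated), via 2H-tautomer 13 (not isolated)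
Conditions: 10 (2.5 equiv), degassed PhMe, 90 °C, Ar, dark
Reagents that add atoms: N,N-dimethylformamide dineopentyl acetal (10), CC(C)(C)COC(OCC(C)(C)C)N(C)C
Why: Proposed new method: thermal ionisation of 10 gives an alkoxyformamidinium ion and neopentoxide, exchange at the acidic lactam N–H of 9 gives aminal ester 11 (N4–C5), and loss of the second alkoxide from 11 leaves an N-acylformamidinium carbon tethered to N4. The alkoxide removes C8–H, which lies between the amidine carbon C8a and the imine nitrogen N7, and the delocalised C8–N7–C6 2-azaallyl anion adds through C6 to the tethered cation (C5–C6) in a 6-exo-trig Mannich-type closure of the pyrazine ring that gives 12 and leaves C8=N7. Loss of dimethylamine across C5–C6 gives 13 and migration of the C2 proton to N7 gives the 7H form 14, so the sum is redox neutral, no oxidant is needed, and the transient centres at C5 and C6 as well as the two centres of 9 all become trigonal, which leaves no stereocentre to control. The closest known reaction types are additions of 2-azaallyl anions and of N-metallated azomethine ylides of α-imino esters to iminium and carbonyl carbons, and the one-carbon annulations in which a formamide acetal bridges an N–H and an acidic C–H with loss of dimethylamine. The step needs bonding at C6 rather than at C8, C2 or N1, and at N4 rather than at N1: from the N4-bound cation the other three sites could only close four-membered rings, intermolecular adducts at the fully substituted C8 and C2 carry no hydrogen for elimination and revert, deprotonation at the more acidic C2–H is likewise reversible and unproductive, and imidazol-4-one anions are known to take carbon electrophiles at the lactam nitrogen. The neopentyl acetal is chosen because it cannot alkylate the acidic N–H and enol sites of 9 and 14 as a methyl acetal would, and a 1,3-proton shift of the aldimine to the ketimine does no harm since both forms give the same anion.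

Step 7
Reactants: 14 O,O'-dibenzylcoelenterazine
Product: 15 coelenterazine
Conditions: H2 (1 atm), 10% Pd/C, degassed MeOH–THF, rt, dark; filtration through Celite under Ar
Reagents that add atoms: none
Why: Catalytic hydrogenolysis of aryl benzyl ethers, which should be much faster than hydrogenation of the highly substituted, electron-rich heterocycle and cannot touch the carbon-bound benzyl groups at C2 and C8, and which ends in a neutral filtrate provided that air is excluded, since the product autoxidises.

## Compound list

1 | N-Boc-L-phenylalanine | CC(C)(C)OC(=O)N[C@@H](Cc1ccccc1)C(=O)O | starting material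
2 | O-benzyl-L-tyrosine methyl ester hydrochloride | N[C@@H](Cc1ccc(OCc2ccccc2)cc1)C(=O)OC.Cl | starting material
3 | N-Boc-L-phenylalanine benzotriazol-1-yl ester | CC(C)(C)OC(=O)N[C@@H](Cc1ccccc1)C(=O)On1nnc2ccccc12 | intermediate (not isolated)
4 | Boc-L-Phe-L-Tyr(Bn)-OMe, methyl N-(N-Boc-L-phenylalanyl)-O-benzyl-L-tyrosinate | CC(C)(C)OC(=O)N[C@@H](Cc1ccccc1)C(=O)N[C@@H](Cc1ccc(OCc2ccccc2)cc1)C(=O)OC | intermediate
5 | Boc-L-Phe-L-Tyr(Bn)-NH2, the primary carboxamide of 4 | CC(C)(C)OC(=O)N[C@@H](Cc1ccccc1)C(=O)N[C@@H](Cc1ccc(OCc2ccccc2)cc1)C(N)=O | intermediate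
6 | (5S)-5-(4-benzyloxybenzyl)-2-[(1S)-1-(tert-butoxycarbonylamino)-2-phenylethyl]-3,5-dihydro-4H-imidazol-4-one | CC(C)(C)OC(=O)N[C@@H](Cc1ccccc1)C1=N[C@@H](Cc2ccc(OCc3ccccc3)cc2)C(=O)N1 | intermediate
7 | (5S)-2-[(1S)-1-amino-2-phenylethyl]-5-(4-benzyloxybenzyl)-3,5-dihydro-4H-imidazol-4-one dihydrochloride | N[C@@H](Cc1ccccc1)C1=N[C@@H](Cc2ccc(OCc3ccccc3)cc2)C(=O)N1.Cl.Cl | intermediate
8 | 4-benzyloxybenzaldehyde | O=Cc1ccc(OCc2ccccc2)cc1 | starting material
9 | (5S)-5-(4-benzyloxybenzyl)-2-[(1S)-1-{(E)-[4-(benzyloxy)benzylidene]amino}-2-phenylethyl]-3,5-dihydro-4H-imidazol-4-one | C(c1ccccc1)Oc1ccc(/C=N/[C@@H](Cc2ccccc2)C2=N[C@@H](Cc3ccc(OCc4ccccc4)cc3)C(=O)N2)cc1 | intermediate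
10 | N,N-dimethylformamide dineopentyl acetal | CC(C)(C)COC(OCC(C)(C)C)N(C)C | starting material
11 | imine 9 bearing a (dimethylamino)(neopentyloxy)methyl group on the lactam nitrogen (the later N4); aminal carbon of undefined configuration | C(c1ccccc1)Oc1ccc(/C=N/[C@@H](Cc2ccccc2)C2=N[C@@H](Cc3ccc(OCc4ccccc4)cc3)C(=O)N2C(OCC(C)(C)C)N(C)C)cc1 | intermediate (not isolated)
12 | 8-benzyl-2-(4-benzyloxybenzyl)-6-(4-benzyloxyphenyl)-5-(dimethylamino)-5,6-dihydroimidazo[1,2-a]pyrazin-3(2H)-one, mixture of stereoisomers | O=C1C(Cc2ccc(OCc3ccccc3)cc2)N=C2C(Cc3ccccc3)=NC(c3ccc(OCc4ccccc4)cc3)C(N(C)C)N12 | intermediate (not isolated)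
13 | 8-benzyl-2-(4-benzyloxybenzyl)-6-(4-benzyloxyphenyl)imidazo[1,2-a]pyrazin-3(2H)-one, C2 of undefined configuration | O=C1C(Cc2ccc(OCc3ccccc3)cc2)N=C2C(Cc3ccccc3)=NC(c3ccc(OCc4ccccc4)cc3)=CN12 | intermediate (not isolated)
14 | O,O'-dibenzylcoelenterazine, 8-benzyl-2-(4-benzyloxybenzyl)-6-(4-benzyloxyphenyl)imidazo[1,2-a]pyrazin-3(7H)-one | O=c1c(Cc2ccc(OCc3ccccc3)cc2)nc2c(Cc3ccccc3)[nH]c(-c3ccc(OCc4ccccc4)cc3)cn1-2 | intermediate
15 | coelenterazine, 8-benzyl-2-(4-hydroxybenzyl)-6-(4-hydroxyphenyl)imidazo[1,2-a]pyrazin-3(7H)-one | O=c1c(Cc2ccc(O)cc2)nc2c(Cc3ccccc3)[nH]c(-c3ccc(O)cc3)cn1-2 | target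

## Count and risks

Total step count: 7. Longest linear sequence: 7 steps (from 1 or 2 to 15).

**Step 6 is the riskiest.**
- The alkoxide may stay on the more acidic C2–H and N–H sites, so that the azaallyl anion is never populated enough to cyclise.
- The aldimine may drift by proton shifts to the ketimine and enamine forms, whose benzylic CH2 could be aminomethylenated irreversibly.
- The one-carbon unit may be taken up at N1 instead of N4.

The fallback sets out from 7 and buys the C5–C6 bond instead of making it. 4-Benzyloxyphenylglyoxal F1 is prepared by Riley oxidation of commercial 4'-benzyloxyacetophenone (SeO2, wet dioxane, reflux). It is condensed with 7 under the conditions of the Jones pyrazine synthesis (NaOH, degassed MeOH, −30 °C → rt, Ar, then AcOH). That condensation of α-amino amides and α-amino amidines with aryl glyoxals is known to place the aryl-bearing carbon next to the former amine nitrogen. The amine of 7 should therefore bind the ketone carbon (C6=N7) and the lactam N–H the aldehyde carbon (N4–C5). Loss of two molecules of water brings the sequence back to the route at 14.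

**Step 3 comes second.**
- Hydroxide may hydrolyse the primary amide faster than the ring closes.
- The peptide nitrogen may attack the Boc carbonyl in a hydantoin-type closure.
- The product anion may autoxidise if traces of air enter.

The fallback sets out from 4, skips step 2 and avoids hydroxide altogether. Lawesson's reagent (THF, 60 °C) thionates the peptide amide in preference to ester and carbamate and gives the thiopeptide Boc-L-Phe-ψ[C(=S)NH]-L-Tyr(Bn)-OMe F2. Methyl iodide and K2CO3 in acetone give the S-methyl thioimidate F3. Ammonium acetate in MeOH at 50 °C displaces methanethiol to give the amidine F4, which closes onto its methyl ester in the same flask. The sequence comes back to the route at 6.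

**Step 7 comes third.**
- The C5=C6 bond of the heterocycle may be over-reduced.
- The basic nitrogen atoms may poison the catalyst.
- The product may autoxidise while the catalyst is filtered off.

The fallback sets out from 14 and replaces reduction by Lewis-acid ether cleavage: BCl3 with pentamethylbenzene as cation scavenger (CH2Cl2, −78 °C, MeOH quench). The medium stays acidic, where the product is least prone to autoxidation. The sequence comes back to the route at 15 and makes no compound outside the list (F0).

## Further compounds

F1 | step 6 | 4-benzyloxyphenylglyoxal | O=CC(=O)c1ccc(OCc2ccccc2)cc1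
F2 | step 3 | Boc-L-Phe-ψ[C(=S)NH]-L-Tyr(Bn)-OMe (thiopeptide) | CC(C)(C)OC(=O)N[C@@H](Cc1ccccc1)C(=S)N[C@@H](Cc1ccc(OCc2ccccc2)cc1)C(=O)OC
F3 | step 3 | S-methyl thioimidate of F2 | CC(C)(C)OC(=O)N[C@@H](Cc1ccccc1)C(SC)=N[C@@H](Cc1ccc(OCc2ccccc2)cc1)C(=O)OC
F4 | step 3 | amidine Boc-L-Phe-ψ[C(=NH)NH]-L-Tyr(Bn)-OMe | CC(C)(C)OC(=O)N[C@@H](Cc1ccccc1)C(=N)N[C@@H](Cc1ccc(OCc2ccccc2)cc1)C(=O)OC
F0 | step 7 | none | none
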